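## Retrosynthetic overview

1. Target ⇐ diol lactone (two acetylations) ⇐ its bis-silyl ether (desilylation).
2. Key disconnection, both rings in one flask: SmI2 ketyl–olefin macrocyclisation of an acyclic (Z,Z)-farnesane-type enal/enoate forms C6–C7 (the bond germacrene A synthase makes from farnesyl diphosphate), then the 12,6-lactone closes (as in costunolide biosynthesis). This step creates C6, C7 and C11.
3. Acyclic precursor ⇐ triene triol by persilylation, cross-metathesis with methyl methacrylate (brings C11–C13) and oxidative unmasking of C6.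
4. Triol ⇐ two cycles of lactone → lactol → Brown allylation (C3, then C9). Both Z-alkenes come from ring templates: 3-methylbutenolide for C4=C5 and a methacrylate-RCM dihydropyranone for C1=C10.
5. Ring order: 10-membered carbocycle first, γ-lactone second, same flask; the earlier rings are temporary templates.

Assumption: the SMILES is read literally, so both ring alkenes are Z and the stereocentres are 3S,6S,7S,9R,11R in germacrane numbering (C12 lactone carbonyl, C6 lactone O–CH, C7 ring-fusion CH, C11 CH–CH3); these atom labels are used throughout.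

Numbering note: substrates, building blocks and atom-donating reagents carry numbers; reagents that give only hydrogen or nothing to the product (DIBAL-H, SmI2, Swern reagents, HF·pyridine, bases, catalysts) are named in the conditions only.

## Route

Step 1
Reactants: 1 3-methylfuran-2(5H)-one
Product: 2 3-methyl-2,5-dihydrofuran-2-ol (lactol; anomer mixture)
Conditions: DIBAL-H (1.1 equiv), CH2Cl2, −78 °C; Rochelle salt; used crude at once
Reagents that add atoms: none
Why: DIBAL-H half-reduction of a lactone stops at the aluminium hemiacetal at −78 °C, giving the lactol that is the ring-locked form of (Z)-4-hydroxy-2-methylbut-2-enal, so the C4=C5 Z geometry is fixed by the ring.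

Step 2
Reactants: 2 3-methyl-2,5-dihydrofuran-2-ol; 3 (−)-B-allyldiisopinocampheylborane
Product: 5 (2Z,4S)-3-methylhepta-2,6-diene-1,4-diol, via ring-opened hydroxy enal 4 (not isolated)
Conditions: 3 (2.2 equiv), Et2O, −78 °C → rt; then HOCH2CH2NH2
Reagents that add atoms: (−)-B-allyldiisopinocampheylborane 3, C=CCB([C@@H]1C[C@@H]2C[C@H]([C@H]1C)C2(C)C)[C@@H]1C[C@@H]2C[C@H]([C@H]1C)C2(C)C
Why: Brown asymmetric allylboration of the aldehyde tautomer through a chair six-membered transition state; the (+)-α-pinene-derived reagent adds allyl to the Si face, which sets C3 as S.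

Step 3
Reactants: 5 (2Z,4S)-3-methylhepta-2,6-diene-1,4-diol; 6 methacryloyl chloride
Product: 7 (2Z,4S)-3-methylhepta-2,6-diene-1,4-diyl bis(2-methylprop-2-enoate)
Conditions: 6 (2.5 equiv), Et3N, DMAP (cat.), CH2Cl2, 0 °C
Reagents that add atoms: methacryloyl chloride 6, C=C(C)C(Cl)=O
Why: DMAP-catalysed O-acylation of both hydroxyls; the C3 ester is the metathesis partner for step 4 and the C6 ester is a temporary protecting group that step 5 removes.

Step 4
Reactants: 7 (2Z,4S)-3-methylhepta-2,6-diene-1,4-diyl bis(2-methylprop-2-enoate)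
Product: 8 (2Z)-3-[(2S)-5-methyl-6-oxo-3,6-dihydro-2H-pyran-2-yl]but-2-en-1-yl 2-methylprop-2-enoate
Conditions: Grubbs II (5 mol%), CH2Cl2 (5 mM), 40 °C
Reagents that add atoms: none
Why: Ring-closing metathesis between the terminal alkene and the secondary methacrylate closes the six-membered unsaturated lactone, so the new trisubstituted C1=C10 alkene is Z by ring constraint; the primary methacrylate could only pair with the hindered trisubstituted alkene and stays intact.

Step 5
Reactants: 8 (2Z)-3-[(2S)-5-methyl-6-oxo-3,6-dihydro-2H-pyran-2-yl]but-2-en-1-yl 2-methylprop-2-enoate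
Product: 9 (6S)-6-[(2Z)-4-hydroxybut-2-en-2-yl]-3-methyl-5,6-dihydro-2H-pyran-2-ol (lactol; anomer mixture)
Conditions: DIBAL-H (3.5 equiv), CH2Cl2, −78 °C; Rochelle salt
Reagents that add atoms: none
Why: DIBAL-H half-reduces the unsaturated δ-lactone to the lactol (masked C9 Z-enal) and in the same operation cleaves the primary methacrylate reductively, freeing C6–OH without a separate deprotection.

Step 6
Reactants: 9 (6S)-6-[(2Z)-4-hydroxybut-2-en-2-yl]-3-methyl-5,6-dihydro-2H-pyran-2-ol; 10 (+)-B-allyldiisopinocampheylborane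
Product: 12 (2Z,4S,6Z,8R)-3,7-dimethylundeca-2,6,10-triene-1,4,8-triol, via ring-opened dihydroxy enal 11 (not isolated)
Conditions: 10 (3.3 equiv), Et2O/THF, −78 → 0 °C; then HOCH2CH2NH2
Reagents that add atoms: (+)-B-allyldiisopinocampheylborane 10, C=CCB([C@H]1C[C@H]2C[C@@H]([C@@H]1C)C2(C)C)[C@H]1C[C@H]2C[C@@H]([C@@H]1C)C2(C)C
Why: Second Brown allylboration on the ring-opened enal; the (−)-α-pinene-derived reagent attacks the Re face under reagent control and sets C9 as R, and chromatographic removal of the minor diastereomer raises the enantiopurity carried from step 2.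

Step 7
Reactants: 12 (2Z,4S,6Z,8R)-3,7-dimethylundeca-2,6,10-triene-1,4,8-triol; 13 chlorotriethylsilane
Product: 14 (2Z,4S,6Z,8R)-3,7-dimethyl-1,4,8-tris[(triethylsilyl)oxy]undeca-2,6,10-triene
Conditions: TESCl (3.6 equiv), imidazole, DMAP (cat.), DMF, 0 °C → rt
Reagents that add atoms: chlorotriethylsilane 13, CC[Si](Cl)(CC)CC
Why: Silyl ether formation; triethylsilyl ethers (not acetates) are carried through step 10 because an acyloxy group at C3 would be expelled from the vinylogous ketyl, and the primary TES ether is the handle for step 9.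

Step 8
Reactants: 14 (2Z,4S,6Z,8R)-3,7-dimethyl-1,4,8-tris[(triethylsilyl)oxy]undeca-2,6,10-triene; 15 methyl methacrylate
Product: 16 methyl (2E,5R,6Z,9S,10Z)-2,6,10-trimethyl-5,9,12-tris[(triethylsilyl)oxy]dodeca-2,6,10-trienoate
Conditions: 15 (10 equiv), Hoveyda–Grubbs II (5 mol%), CH2Cl2, 40 °C
Reagents that add atoms: methyl methacrylate 15, C=C(C)C(=O)OC
Why: Olefin cross-metathesis of the terminal alkene with the 1,1-disubstituted acrylate gives the trisubstituted enoate as the E isomer, while the two hindered trisubstituted alkenes are spectators.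

Step 9
Reactants: 16 methyl (2E,5R,6Z,9S,10Z)-2,6,10-trimethyl-5,9,12-tris[(triethylsilyl)oxy]dodeca-2,6,10-trienoate
Product: 17 methyl (2E,5R,6Z,9S,10Z)-2,6,10-trimethyl-12-oxo-5,9-bis[(triethylsilyl)oxy]dodeca-2,6,10-trienoate
Conditions: (COCl)2, DMSO, CH2Cl2, −78 → −40 °C; then Et3N, −78 → −20 °C
Reagents that add atoms: none
Why: Swern oxidation with in-flask O–Si cleavage: the chlorosulfonium reagent attacks only the unhindered primary TES ether and the alkoxysulfonium ion collapses to the aldehyde, the two secondary TES ethers and the Z geometry being retained at low temperature.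

Step 10
Reactants: 17 methyl (2E,5R,6Z,9S,10Z)-2,6,10-trimethyl-12-oxo-5,9-bis[(triethylsilyl)oxy]dodeca-2,6,10-trienoate
Product: 19 (3R,3aS,5R,6Z,9S,10Z,11aS)-3,6,10-trimethyl-5,9-bis[(triethylsilyl)oxy]-3a,4,5,8,9,11a-hexahydrocyclodeca[b]furan-2(3H)-one, via hydroxy ester 18 (not isolated)
Conditions: SmI2 (3 equiv), t-BuOH (3 equiv), THF, −78 °C, slow addition of 17 (final 2 mM); then → 0 °C; aq NH4Cl
Reagents that add atoms: none
Why: Proposed new method: SmI2 reduces the aldehyde to a Sm(III)-bound ketyl whose carbon (C6) adds to the enoate β-carbon (C7), held near by Sm(III) chelation to the ester carbonyl; a second SmI2 gives the samarium enolate, t-BuOH protonates C11 anti to C8 (11R, H-11 cis to H-7), and the C6 samarium alkoxide closes the 12,6-lactone with loss of methanol; with the ring arms C5 and C8 anti in the chelated transition state the fusion is trans (6S,7S), whereas the sense relative to C3/C9 rests only on both OTES groups staying pseudo-equatorial and is the least secure prediction; −78 °C keeps the allylic ketyl from losing its Z geometry; the closest known reaction type is the SmI2 ketyl–olefin coupling/lactonisation of aldehydes with α,β-unsaturated esters (Fukuzawa γ-lactone synthesis) and its intramolecular 5- to 8-membered-ring versions, here stretched to a 10-membered ring and a conjugated Z-enal.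

Step 11
Reactants: 19 (3R,3aS,5R,6Z,9S,10Z,11aS)-3,6,10-trimethyl-5,9-bis[(triethylsilyl)oxy]-3a,4,5,8,9,11a-hexahydrocyclodeca[b]furan-2(3H)-one
Product: 20 (3R,3aS,5R,6Z,9S,10Z,11aS)-5,9-dihydroxy-3,6,10-trimethyl-3a,4,5,8,9,11a-hexahydrocyclodeca[b]furan-2(3H)-one
Conditions: HF·pyridine, pyridine, THF, 0 °C
Reagents that add atoms: none
Why: Fluoride cleavage of the two secondary Si–O bonds under buffered, non-basic conditions, which leaves the lactone and the kinetically set C11 centre untouched.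

Step 12
Reactants: 20 (3R,3aS,5R,6Z,9S,10Z,11aS)-5,9-dihydroxy-3,6,10-trimethyl-3a,4,5,8,9,11a-hexahydrocyclodeca[b]furan-2(3H)-one; 21 acetic anhydride
Product: 22 (3R,3aS,5R,6Z,9S,10Z,11aS)-3,6,10-trimethyl-2-oxo-2,3,3a,4,5,8,9,11a-octahydrocyclodeca[b]furan-5,9-diyl diacetate (CNP0226482.4)
Conditions: Ac2O, pyridine, DMAP (cat.), CH2Cl2, 0 °C → rt
Reagents that add atoms: acetic anhydride 21, CC(=O)OC(C)=O
Why: DMAP-catalysed O-acetylation of both secondary allylic alcohols; no bond to a stereocentre is broken.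

## Compound list

1 | 3-methylfuran-2(5H)-one | CC1=CCOC1=O | starting material
2 | 3-methyl-2,5-dihydrofuran-2-ol | CC1=CCOC1O | intermediate
3 | (−)-B-allyldiisopinocampheylborane (from (+)-α-pinene) | C=CCB([C@@H]1C[C@@H]2C[C@H]([C@H]1C)C2(C)C)[C@@H]1C[C@@H]2C[C@H]([C@H]1C)C2(C)C | starting material
4 | (2Z)-4-hydroxy-2-methylbut-2-enal | O=C/C(C)=C\CO | intermediate
5 | (2Z,4S)-3-methylhepta-2,6-diene-1,4-diol | C=CC[C@H](O)/C(C)=C\CO | intermediate
6 | methacryloyl chloride | C=C(C)C(Cl)=O | starting material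
7 | (2Z,4S)-3-methylhepta-2,6-diene-1,4-diyl bis(2-methylprop-2-enoate) | C=CC[C@H](OC(=O)C(C)=C)/C(C)=C\COC(=O)C(C)=C | intermediate
8 | (2Z)-3-[(2S)-5-methyl-6-oxo-3,6-dihydro-2H-pyran-2-yl]but-2-en-1-yl 2-methylprop-2-enoate | O=C1O[C@@H](CC=C1C)/C(C)=C\COC(=O)C(C)=C | intermediate
9 | (6S)-6-[(2Z)-4-hydroxybut-2-en-2-yl]-3-methyl-5,6-dihydro-2H-pyran-2-ol | OC1O[C@@H](CC=C1C)/C(C)=C\CO | intermediate
10 | (+)-B-allyldiisopinocampheylborane (from (−)-α-pinene) | C=CCB([C@H]1C[C@H]2C[C@@H]([C@@H]1C)C2(C)C)[C@H]1C[C@H]2C[C@@H]([C@@H]1C)C2(C)C | starting material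
11 | (2Z,5S,6Z)-5,8-dihydroxy-2,6-dimethylocta-2,6-dienal | O=C/C(C)=C\C[C@H](O)/C(C)=C\CO | intermediate
12 | (2Z,4S,6Z,8R)-3,7-dimethylundeca-2,6,10-triene-1,4,8-triol | C=CC[C@@H](O)/C(C)=C\C[C@H](O)/C(C)=C\CO | intermediate
13 | chlorotriethylsilane | CC[Si](Cl)(CC)CC | starting material
14 | (2Z,4S,6Z,8R)-3,7-dimethyl-1,4,8-tris[(triethylsilyl)oxy]undeca-2,6,10-triene | C=CC[C@@H](O[Si](CC)(CC)CC)/C(C)=C\C[C@H](O[Si](CC)(CC)CC)/C(C)=C\CO[Si](CC)(CC)CC | intermediate
15 | methyl methacrylate | C=C(C)C(=O)OC | starting material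
16 | methyl (2E,5R,6Z,9S,10Z)-2,6,10-trimethyl-5,9,12-tris[(triethylsilyl)oxy]dodeca-2,6,10-trienoate | COC(=O)/C(C)=C/C[C@@H](O[Si](CC)(CC)CC)/C(C)=C\C[C@H](O[Si](CC)(CC)CC)/C(C)=C\CO[Si](CC)(CC)CC | intermediate
17 | methyl (2E,5R,6Z,9S,10Z)-2,6,10-trimethyl-12-oxo-5,9-bis[(triethylsilyl)oxy]dodeca-2,6,10-trienoate | COC(=O)/C(C)=C/C[C@@H](O[Si](CC)(CC)CC)/C(C)=C\C[C@H](O[Si](CC)(CC)CC)/C(C)=C\C=O | intermediate
18 | methyl (2R)-2-[(1S,2S,3Z,5S,7Z,9R)-2-hydroxy-4,8-dimethyl-5,9-bis[(triethylsilyl)oxy]cyclodeca-3,7-dien-1-yl]propanoate | CC[Si](CC)(CC)O[C@H]1C/C=C(/C)[C@H](O[Si](CC)(CC)CC)C[C@H]([C@@H](/C=C\1C)O)[C@@H](C)C(=O)OC | intermediate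
19 | (3R,3aS,5R,6Z,9S,10Z,11aS)-3,6,10-trimethyl-5,9-bis[(triethylsilyl)oxy]-3a,4,5,8,9,11a-hexahydrocyclodeca[b]furan-2(3H)-one | CC[Si](CC)(CC)O[C@H]1C/C=C(/C)[C@H](O[Si](CC)(CC)CC)C[C@@H]2[C@@H](/C=C\1C)OC(=O)[C@@H]2C | intermediate
20 | (3R,3aS,5R,6Z,9S,10Z,11aS)-5,9-dihydroxy-3,6,10-trimethyl-3a,4,5,8,9,11a-hexahydrocyclodeca[b]furan-2(3H)-one | O[C@H]1C/C=C(/C)[C@H](O)C[C@@H]2[C@@H](/C=C\1C)OC(=O)[C@@H]2C | intermediate
21 | acetic anhydride | CC(=O)OC(C)=O | starting material
22 | (3R,3aS,5R,6Z,9S,10Z,11aS)-3,6,10-trimethyl-2-oxo-2,3,3a,4,5,8,9,11a-octahydrocyclodeca[b]furan-5,9-diyl diacetate (CNP0226482.4) | CC(=O)O[C@H]1C/C=C(/C)[C@H](OC(C)=O)C[C@@H]2[C@@H](/C=C\1C)OC(=O)[C@@H]2C | target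

## Step count and weak points

Total step count: 12. Longest linear sequence: 12 (fully linear from 1).

**Step 10, SmI2 macrocyclisation/lactonisation (highest risk).** It can fail by pinacol dimerisation, simple reduction of the enal, 6-exo closure of the ketyl onto C1=C10, loss of the C4=C5 Z geometry, or by giving the wrong C6/C7 pair relative to C3/C9. The fallback sets out from 14 and keeps the C6–C7 ring closure but makes it an allyl-metal addition. Cross-metathesis of 14 with methyl 2-(bromomethyl)acrylate (Hoveyda–Grubbs II) gives methyl (2Z,5R,6Z,9S,10Z)-2-(bromomethyl)-6,10-dimethyl-5,9,12-tris[(triethylsilyl)oxy]dodeca-2,6,10-trienoate F1. Selective Swern oxidation of its primary TES ether gives the aldehyde methyl (2Z,5R,6Z,9S,10Z)-2-(bromomethyl)-6,10-dimethyl-12-oxo-5,9-bis[(triethylsilyl)oxy]dodeca-2,6,10-trienoate F2. Intramolecular Nozaki–Hiyama–Kishi allylation (CrCl2, THF/DMF, high dilution, with a Kishi-type chiral sulfonamide ligand if the substrate bias at C6 is wrong) closes the ring and lactonises to the α-methylene lactone (3aS,5R,6Z,9S,10Z,11aR)-6,10-dimethyl-3-methylidene-5,9-bis[(triethylsilyl)oxy]-3a,4,5,8,9,11a-hexahydrocyclodeca[b]furan-2(3H)-one F3. Conjugate reduction with L-Selectride at −78 °C and kinetic protonation of the lactone enolate anti to C8 (2,6-di-tert-butylphenol) comes back to the route at 19.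

**Step 2, allylboration of lactol 2.** The 2,5-dihydrofuran-2-ol can aromatise to 3-methylfuran, and lactols react more slowly and less selectively than free aldehydes. The fallback sets out from 1 and uses a protected open-chain enal instead of the lactol. Aminolysis of 1 with Me(MeO)NH·HCl/Me2AlCl gives (2Z)-4-hydroxy-N-methoxy-N,2-dimethylbut-2-enamide F4, which is silylated at once (TESCl, imidazole) to stop relactonisation, giving (2Z)-N-methoxy-N,2-dimethyl-4-[(triethylsilyl)oxy]but-2-enamide F5. DIBAL-H at −78 °C gives (2Z)-2-methyl-4-[(triethylsilyl)oxy]but-2-enal F6. Allylboration with 3 gives (2Z,4S)-3-methyl-1-[(triethylsilyl)oxy]hepta-2,6-dien-4-ol F7, and PPTS in methanol removes the primary TES group to come back to the route at 5.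

**Step 9, direct oxidative desilylation.** It can fail if the secondary allylic TES ethers are also attacked or if triethylamine isomerises the Z-enal. The fallback sets out from 16 and separates Si–O cleavage from oxidation. Catalytic PPTS in MeOH/CH2Cl2 at −10 °C cleaves only the primary TES ether to give methyl (2E,5R,6Z,9S,10Z)-12-hydroxy-2,6,10-trimethyl-5,9-bis[(triethylsilyl)oxy]dodeca-2,6,10-trienoate F8, and neutral MnO2 in CH2Cl2 oxidises this allylic alcohol to come back to the route at 17.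

## Further compounds

F1 | step 10 | methyl (2Z,5R,6Z,9S,10Z)-2-(bromomethyl)-6,10-dimethyl-5,9,12-tris[(triethylsilyl)oxy]dodeca-2,6,10-trienoate | COC(=O)/C(CBr)=C/C[C@@H](O[Si](CC)(CC)CC)/C(C)=C\C[C@H](O[Si](CC)(CC)CC)/C(C)=C\CO[Si](CC)(CC)CC
F2 | step 10 | methyl (2Z,5R,6Z,9S,10Z)-2-(bromomethyl)-6,10-dimethyl-12-oxo-5,9-bis[(triethylsilyl)oxy]dodeca-2,6,10-trienoate | COC(=O)/C(CBr)=C/C[C@@H](O[Si](CC)(CC)CC)/C(C)=C\C[C@H](O[Si](CC)(CC)CC)/C(C)=C\C=O
F3 | step 10 | (3aS,5R,6Z,9S,10Z,11aR)-6,10-dimethyl-3-methylidene-5,9-bis[(triethylsilyl)oxy]-3a,4,5,8,9,11a-hexahydrocyclodeca[b]furan-2(3H)-one | CC[Si](CC)(CC)O[C@H]1C/C=C(/C)[C@H](O[Si](CC)(CC)CC)C[C@@H]2[C@@H](/C=C\1C)OC(=O)C2=C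
F4 | step 2 | (2Z)-4-hydroxy-N-methoxy-N,2-dimethylbut-2-enamide | CON(C)C(=O)/C(C)=C\CO
F5 | step 2 | (2Z)-N-methoxy-N,2-dimethyl-4-[(triethylsilyl)oxy]but-2-enamide | CON(C)C(=O)/C(C)=C\CO[Si](CC)(CC)CC
F6 | step 2 | (2Z)-2-methyl-4-[(triethylsilyl)oxy]but-2-enal | O=C/C(C)=C\CO[Si](CC)(CC)CC
F7 | step 2 | (2Z,4S)-3-methyl-1-[(triethylsilyl)oxy]hepta-2,6-dien-4-ol | C=CC[C@H](O)/C(C)=C\CO[Si](CC)(CC)CC
F8 | step 9 | methyl (2E,5R,6Z,9S,10Z)-12-hydroxy-2,6,10-trimethyl-5,9-bis[(triethylsilyl)oxy]dodeca-2,6,10-trienoate | COC(=O)/C(C)=C/C[C@@H](O[Si](CC)(CC)CC)/C(C)=C\C[C@H](O[Si](CC)(CC)CC)/C(C)=C\CO
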